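(The earlier runs and the new flask are calculated for substances that don't exist, and the scatter is random.)

Counted in moles per mole of free catalyst charged, the impurity stands at 0.469 in the autumn run, 0.719 in the midnight run and 0.969 in the flask, with substrates, reagent and catalyst charged alike.

all flasks: left-handed substrate 0.032 M; right-handed substrate 0.032 M; free catalyst 0.32 mM

| charge | reagent | impurity | remark |
|---|---|---|---|
| autumn | 0.096 M | 0.15 mM | run made earlier |
| midnight | 0.096 M | 0.23 mM | run made earlier |
| flask | 0.0960 M | 0.31 mM |  |

| run | time / min | left-handed product / % | left-handed substrate / % |
|---|---|---|---|
| autumn | 0.250 | 2.2 | 46.7 |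
| autumn | 0.667 | 7.3 | 42.1 |
| autumn | 1.33 | 14.2 | 36.1 |
| autumn | 2.00 | 19.3 | 30.6 |
| autumn | 3.00 | 26.4 | 24.0 |
| autumn | 4.00 | 31.2 | 18.1 |
| midnight | 0.667 | 6.7 | 41.9 |
| midnight | 1.33 | 13.0 | 36.7 |
| midnight | 2.00 | 18.1 | 31.7 |
| midnight | 2.50 | 20.7 | 28.9 |
| midnight | 3.00 | 23.2 | 26.2 |
| midnight | 4.00 | 27.9 | 21.9 |

(readings scatter by 0.3 percentage points)

- apparent order in reagent when 20% of the left-handed substrate and right-handed substrate together are converted (percent change of the rate of making left-handed product for one percent more reagent charged)

- free catalyst is single-handed; left-handed substrate and right-handed substrate are mirror images of each other, charged as a racemate, each of them at the stated concentration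
- the numbers in the tables scatter by 0.3 percentage points (one standard deviation)
- what may be going on: free catalyst + left-handed substrate <-> catalyst intermediate A; free catalyst + right-handed substrate <-> catalyst intermediate B; reagent + catalyst intermediate A -> free catalyst + left-handed product; reagent + catalyst intermediate B -> free catalyst + right-handed product; free catalyst + impurity -> spent catalyst
- no earlier run changes the charge of reagent; that part of a forecast is a guess

The bench rule for a round whose slow step takes up reagent (the rate-limiting step) gives an order of one in reagent, provided the working catalyst stays constant. In the flask that proviso is in doubt, because the impurity charged is enough to take up nearly all of the catalyst charged.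

The runs give a reading of how much. From 2.00 min to 4.00 min, the midnight run makes 0.824 of the left-handed product that the autumn run makes, a reading with sizeable scatter. Taking this as the ratio of working catalyst, with the same fraction of impurity reacted in both runs, that fraction is 0.530. This reckoning then puts the flask at 0.486 for the fraction of the catalyst charged not yet spent, the working share, around the middle of that span. The same share is used for 20% conversion, since the left-handed product of the midnight run passes that level inside the span, from 18.1% to 20.7%.

Assume the share decays at a steady fractional pace that reagent does not touch. Product made is then proportional to reagent times the share lost. At fixed conversion, one percent more reagent makes the lost share one percent smaller, which raises the working share by (lost share / working share) percent. Adding reagent's own percent, the order is one over the working share, which this reckoning puts at 2.06.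

The forecast gives 0.4, within 0.1 to 0.8: “Reagent dependence is therefore probably partial”. The flask gives 1.9, lower than the reckoning's figure.

    free catalyst + left-handed substrate ⇌ catalyst intermediate A (K = 640 M⁻¹, k = 1600 M⁻¹ s⁻¹)
    free catalyst + right-handed substrate ⇌ catalyst intermediate B (K = 40.0 M⁻¹, k = 450 M⁻¹ s⁻¹)
    reagent + catalyst intermediate A → free catalyst + left-handed product (k = 4.90 M⁻¹ s⁻¹)
    reagent + catalyst intermediate B → free catalyst + right-handed product (k = 2.20 M⁻¹ s⁻¹)
    free catalyst + impurity → spent catalyst (k = 410 M⁻¹ s⁻¹)

With substrate and reagent as charged, free catalyst passes into catalyst intermediate A at 3100 min⁻¹ per free catalyst, while catalyst intermediate A meets reagent at 28 min⁻¹, a ratio of 109, and at 3.00 min the flask holds 32.9% of its catalyst as catalyst intermediate A (the resting state) against 3.24% as free catalyst. Counting catalyst intermediate A, catalyst intermediate B and free catalyst, the working share in the flask at that time is 40.2%, below the reckoned 0.486, and spent catalyst stands at 59.8%.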